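**Plan**

- Retrosynthesis: cut the ester C–O bond (arachidonic acid plus the C20 allylic alcohol 10), then cut ring bonds C4–C5 and C1–C6 of the cyclohexene in one retro-[4+2] step to the open-chain tetraene 5 and methacrolein (an isobutene equivalent whose formyl group later becomes methyl), then trace the diene end back to farnesol.
- Enabling feature: in the 2,6,6-trimethylcyclohex-2-enyl ring (C1 = stereogenic CH, C2 = C–CH3, C3 = CH, C4 and C5 = CH2, C6 = CMe2) the C2=C3 double bond lies opposite the C5–C6 bond, and C1 is the allylic end of a former (E)-1-alkyl-2-methylbuta-1,3-diene. This is a cyclohexene (Diels–Alder) retron.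
- Forward order: the chain is finished first (farnesol → silyl ether → terminal (E)-enal → 1,3-diene), the only ring is then closed on the chain end by one cycloaddition, and formyl-to-methyl reduction, desilylation and esterification follow.
- Stereochemistry: the two E-alkenes come from (2E,6E)-farnesol and the four Z-alkenes from arachidonic acid. The single stereocentre C1 comes from a chiral oxazaborolidinium catalyst, which fixes C6 and, through the endo transition state and the E-diene, C1; C6 then becomes CMe2.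

Key step: step 4

Assumption: the (S)-configured oxazaborolidinium catalyst is taken to deliver the diene to the α-Re face of bound methacrolein, as the accepted model for 2-substituted acroleins indicates; if the opposite sense were found with this diene, the catalyst from (R)-diphenylprolinol would be used with no other change.

**Route**

Step 1
Reactants: 1 (2E,6E)-farnesol
Product: 2 tert-butyldiphenyl{[(2E,6E)-3,7,11-trimethyldodeca-2,6,10-trien-1-yl]oxy}silane
Conditions: TBDPSCl, imidazole, CH2Cl2, 0 °C to rt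
Reagents that add atoms: tert-butyl(chloro)diphenylsilane, CC(C)(C)[Si](Cl)(c1ccccc1)c1ccccc1
Why: Imidazole-promoted silylation of the primary allylic alcohol gives a bulky, weakly Lewis-basic ether that should survive the oxidation, the ylide and the Lewis acid of the later steps; no stereocentre is made and the E-alkenes are untouched.

Step 2
Reactants: 2 tert-butyldiphenyl{[(2E,6E)-3,7,11-trimethyldodeca-2,6,10-trien-1-yl]oxy}silane
Product: 4 (2E,6E,10E)-12-(tert-butyldiphenylsilyloxy)-2,6,10-trimethyldodeca-2,6,10-trienal, via allylic alcohol 3 (not isolated)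
Conditions: SeO2 (cat.), tBuOOH, salicylic acid (cat.), CH2Cl2, 0 °C to rt, partial conversion; filter; then MnO2, CH2Cl2, rt
Reagents that add atoms: tert-butyl hydroperoxide, CC(C)(C)OO (source of the new oxygen, delivered through catalytic selenium dioxide, O=[Se]=O)
Why: Catalytic SeO2 allylic hydroxylation (ene reaction, then [2,3]-sigmatropic shift) should attack the most accessible and most electron-rich alkene, the terminal isopropylidene, at its (E)-methyl group, and MnO2 oxidation of the allylic alcohol then converges alcohol and any enal already formed to the (E)-enal.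

Step 3
Reactants: 4 (2E,6E,10E)-12-(tert-butyldiphenylsilyloxy)-2,6,10-trimethyldodeca-2,6,10-trienal
Product: 5 tert-butyldiphenyl{[(2E,6E,10E)-3,7,11-trimethyltrideca-2,6,10,12-tetraen-1-yl]oxy}silane
Conditions: Ph3PCH3Br, n-BuLi, THF, 0 °C; then 4, −78 °C to rt
Reagents that add atoms: methyltriphenylphosphonium bromide, C[P+](c1ccccc1)(c1ccccc1)c1ccccc1.[Br-]
Why: Wittig methylenation with the non-stabilised ylide adds 1,2 to the enal only and keeps the E geometry of the C10=C11 bond, which should give the (E)-1-alkyl-2-methylbuta-1,3-diene unit C10=C11–C12=C13.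

Step 4
Reactants: 5 tert-butyldiphenyl{[(2E,6E,10E)-3,7,11-trimethyltrideca-2,6,10,12-tetraen-1-yl]oxy}silane; 6 methacrolein (2-methylprop-2-enal)
Product: 7 (1S,2R)-2-[(3E,7E)-9-(tert-butyldiphenylsilyloxy)-3,7-dimethylnona-3,7-dien-1-yl]-1,3-dimethylcyclohex-3-ene-1-carbaldehyde
Conditions: 6 (5 equiv), (S)-3,3-diphenyl-1-(o-tolyl)tetrahydro-1H,3H-pyrrolo[1,2-c][1,3,2]oxazaborole (C24H24BNO, 20 mol%), HNTf2 (18 mol%), CH2Cl2, −78 to −40 °C
Reagents that add atoms: none
Why: The N-protonated oxazaborolidine binds methacrolein at boron (s-trans enal), lowers its LUMO and screens one enal face, so the diene C10=C11–C12=C13 of 5 should add in a concerted but asynchronous [4+2] cycloaddition in which the C13–Cβ bond (ring C4–C5) runs ahead of the C10–Cα bond (ring C1–C6). The closest known reaction type is the oxazaborolidinium-catalysed enantioselective Diels–Alder reaction of 2-substituted acroleins with open-chain 1,3-dienes. The six-membered ring is closed by this suprafacial intermolecular [4π+2π] cycloaddition, which also leaves the new C2=C3 double bond exactly where the target has it. The quaternary C6 is set by the catalyst (addition to the unshielded α-Re face should give 1S), and C1 follows from C6 through the endo transition state (formyl group under the diene) and the E geometry of C10=C11, which place the side chain cis to the formyl group (2R here, the S centre of the target once formyl has become methyl). The step needs regioselectivity, endo selectivity and chemoselectivity: the alkyl group on the diene terminus C10 is the stronger director (largest HOMO coefficient at the unhindered C13) and should outweigh the C11 methyl, Lewis-acid activation sharpens both this and the endo preference, and only the conjugated diene should react, the two isolated trisubstituted alkenes and the bulky silyl ether being inert at −78 °C. The minor exo adduct, which would lower the enantiomeric purity of C1 after step 5, should be removed by chromatography at this stage.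

Step 5
Reactants: 7 (1S,2R)-2-[(3E,7E)-9-(tert-butyldiphenylsilyloxy)-3,7-dimethylnona-3,7-dien-1-yl]-1,3-dimethylcyclohex-3-ene-1-carbaldehyde
Product: 9 tert-butyl{[(2E,6E)-3,7-dimethyl-9-[(1S)-2,6,6-trimethylcyclohex-2-en-1-yl]nona-2,6-dien-1-yl]oxy}diphenylsilane, via silylhydrazone 8 (not isolated)
Conditions: TBSNHNHTBS, Sc(OTf)3 (1 mol%), CH2Cl2, 23 °C; evaporate; then KOtBu, tBuOH, DMSO, 23 °C
Reagents that add atoms: 1,2-bis(tert-butyldimethylsilyl)hydrazine, CC(C)(C)[Si](C)(C)NN[Si](C)(C)C(C)(C)C (its N–N–Si unit is carried by intermediate 8 only; product 9 gains hydrogen alone)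
Why: Wolff–Kishner reduction in its mild N-silylhydrazone form: condensation gives the N-silyl hydrazone, which alkoxide in DMSO should convert at room temperature through the diazene anion and loss of N2 into a methyl group, so C6 becomes the gem-dimethyl carbon while C1, which has no acidifying neighbour, keeps its configuration.

Step 6
Reactants: 9 tert-butyl{[(2E,6E)-3,7-dimethyl-9-[(1S)-2,6,6-trimethylcyclohex-2-en-1-yl]nona-2,6-dien-1-yl]oxy}diphenylsilane
Product: 10 (2E,6E)-3,7-dimethyl-9-[(1S)-2,6,6-trimethylcyclohex-2-en-1-yl]nona-2,6-dien-1-ol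
Conditions: TBAF, THF, 0 °C to rt
Reagents that add atoms: none
Why: Fluoride-induced desilylation (Si–F bond formation) should free the primary allylic alcohol without touching the alkenes or the stereocentre.

Step 7
Reactants: 10 (2E,6E)-3,7-dimethyl-9-[(1S)-2,6,6-trimethylcyclohex-2-en-1-yl]nona-2,6-dien-1-ol; 11 arachidonic acid ((5Z,8Z,11Z,14Z)-icosa-5,8,11,14-tetraenoic acid)
Product: 12 (2E,6E)-3,7-dimethyl-9-[(1S)-2,6,6-trimethylcyclohex-2-en-1-yl]nona-2,6-dien-1-yl (5Z,8Z,11Z,14Z)-icosa-5,8,11,14-tetraenoate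
Conditions: DCC, DMAP (cat.), CH2Cl2, 0 °C to rt, argon, dark
Reagents that add atoms: none
Why: Steglich esterification (carbodiimide activation, DMAP acyl transfer) should join acid and primary allylic alcohol under neutral conditions at or below room temperature, so the skipped all-Z tetraene is not isomerised or oxidised and the allylic alcohol does not ionise.

**Compound list**

1 | (2E,6E)-farnesol | OC/C=C(\C)CC/C=C(\C)CCC=C(C)C | starting material
2 | tert-butyldiphenyl{[(2E,6E)-3,7,11-trimethyldodeca-2,6,10-trien-1-yl]oxy}silane | CC(C)(C)[Si](c1ccccc1)(c1ccccc1)OC/C=C(\C)CC/C=C(\C)CCC=C(C)C | intermediate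
3 | (2E,6E,10E)-12-(tert-butyldiphenylsilyloxy)-2,6,10-trimethyldodeca-2,6,10-trien-1-ol | CC(C)(C)[Si](c1ccccc1)(c1ccccc1)OC/C=C(\C)CC/C=C(\C)CC/C=C(\C)CO | intermediate
4 | (2E,6E,10E)-12-(tert-butyldiphenylsilyloxy)-2,6,10-trimethyldodeca-2,6,10-trienal | CC(C)(C)[Si](c1ccccc1)(c1ccccc1)OC/C=C(\C)CC/C=C(\C)CC/C=C(\C)C=O | intermediate
5 | tert-butyldiphenyl{[(2E,6E,10E)-3,7,11-trimethyltrideca-2,6,10,12-tetraen-1-yl]oxy}silane | CC(C)(C)[Si](c1ccccc1)(c1ccccc1)OC/C=C(\C)CC/C=C(\C)CC/C=C(\C)C=C | intermediate
6 | methacrolein (2-methylprop-2-enal) | CC(=C)C=O | starting material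
7 | (1S,2R)-2-[(3E,7E)-9-(tert-butyldiphenylsilyloxy)-3,7-dimethylnona-3,7-dien-1-yl]-1,3-dimethylcyclohex-3-ene-1-carbaldehyde | CC(C)(C)[Si](c1ccccc1)(c1ccccc1)OC/C=C(\C)CC/C=C(\C)CC[C@@H]1C(C)=CCC[C@]1(C)C=O | intermediate
8 | (E)-N-(tert-butyldimethylsilyl)hydrazone of aldehyde 7 | CC(C)(C)[Si](c1ccccc1)(c1ccccc1)OC/C=C(\C)CC/C=C(\C)CC[C@@H]1C(C)=CCC[C@]1(C)/C=N/N[Si](C)(C)C(C)(C)C | intermediate
9 | tert-butyl{[(2E,6E)-3,7-dimethyl-9-[(1S)-2,6,6-trimethylcyclohex-2-en-1-yl]nona-2,6-dien-1-yl]oxy}diphenylsilane | CC(C)(C)[Si](c1ccccc1)(c1ccccc1)OC/C=C(\C)CC/C=C(\C)CC[C@@H]1C(C)=CCCC1(C)C | intermediate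
10 | (2E,6E)-3,7-dimethyl-9-[(1S)-2,6,6-trimethylcyclohex-2-en-1-yl]nona-2,6-dien-1-ol | OC/C=C(\C)CC/C=C(\C)CC[C@@H]1C(C)=CCCC1(C)C | intermediate
11 | arachidonic acid, (5Z,8Z,11Z,14Z)-icosa-5,8,11,14-tetraenoic acid | CCCCC/C=C\C/C=C\C/C=C\C/C=C\CCCC(=O)O | starting material
12 | (2E,6E)-3,7-dimethyl-9-[(1S)-2,6,6-trimethylcyclohex-2-en-1-yl]nona-2,6-dien-1-yl (5Z,8Z,11Z,14Z)-icosa-5,8,11,14-tetraenoate | CCCCC/C=C\C/C=C\C/C=C\C/C=C\CCCC(=O)OC/C=C(\C)CC/C=C(\C)CC[C@@H]1C(C)=CCCC1(C)C | target

**Step count and risks**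

Total step count: 7. Longest linear sequence: 7 steps (1 to 12).

Steps most likely to fail:

1. Step 4. One catalytic event must deliver regio-, endo/exo and facial control together. Possible failures are competing bonding of the methacrolein α-carbon to the unsubstituted diene terminus, a weak endo preference caused by the α-methyl group (which would lower the enantiomeric purity of C1 once C6 is made symmetric), and acid-triggered cyclisation or ene reaction of the polyene. Fallback, from 5 back to 7: an auxiliary-controlled Diels–Alder reaction of 5 with (R)-3-acryloyl-4-benzyloxazolidin-2-one (C=CC(=O)N1[C@H](Cc2ccccc2)COC1=O; Et2AlCl, CH2Cl2, −78 °C). The diene should add to the chelated s-cis imide on the face remote from the benzyl group with high endo and 'ortho' preference, which should give the cis-imide (4R)-4-benzyl-3-{[(1S,2S)-2-[(3E,7E)-9-(tert-butyldiphenylsilyloxy)-3,7-dimethylnona-3,7-dien-1-yl]-3-methylcyclohex-3-en-1-yl]carbonyl}oxazolidin-2-one F1. MeOMgBr in MeOH at 0 °C should exchange the auxiliary for the methyl ester F2. LiN(iPr)2 and then MeI in THF at −78 °C should methylate the enolate on the face away from the neighbouring side chain to give the quaternary methyl ester F3. iBu2AlH in CH2Cl2 at −78 °C should reduce the hindered ester F3 to aldehyde 7, where the route resumes.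

2. Step 2. The oxidation may not discriminate cleanly between the terminal and the internal trisubstituted alkenes, may over-oxidise, or may stall at low conversion. Fallback, from 2 back to 4: terminal-selective bromohydrin formation (NBS, THF–H2O, 0 °C) should give the racemic bromohydrin F4. K2CO3 in MeOH should close it to the terminal epoxide F5. HIO4 in THF–H2O should cleave F5, with loss of acetone, to the aldehyde (4E,8E)-10-(tert-butyldiphenylsilyloxy)-4,8-dimethyldeca-4,8-dienal F6. An E-selective Wittig reaction of F6 with the stabilised ylide 2-(triphenylphosphoranylidene)propanal (toluene, 80 °C) should give enal 4.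

3. Step 5. Condensation at the neopentyl-type aldehyde may be slow or lead to azine formation, and the basic medium may cause loss of the silyl group or migration of the ring double bond. Fallback, from 7 to 9 without any hydrazone: NaBH4 in MeOH at 0 °C should give the neopentyl alcohol [(1S,2R)-2-[(3E,7E)-9-(tert-butyldiphenylsilyloxy)-3,7-dimethylnona-3,7-dien-1-yl]-1,3-dimethylcyclohex-3-en-1-yl]methanol F7. TsCl, pyridine and DMAP at rt should give its 4-methylbenzenesulfonate F8. Hydride displacement with LiEt3BH in THF at reflux, a reagent suited to neopentyl sulfonates, should give 9.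

Further compounds
F1 | step 4 | (4R)-4-benzyl-3-{[(1S,2S)-2-[(3E,7E)-9-(tert-butyldiphenylsilyloxy)-3,7-dimethylnona-3,7-dien-1-yl]-3-methylcyclohex-3-en-1-yl]carbonyl}oxazolidin-2-one | CC(C)(C)[Si](c1ccccc1)(c1ccccc1)OC/C=C(\C)CC/C=C(\C)CC[C@@H]1C(C)=CCC[C@@H]1C(=O)N1[C@H](Cc2ccccc2)COC1=O
F2 | step 4 | methyl (1S,2S)-2-[(3E,7E)-9-(tert-butyldiphenylsilyloxy)-3,7-dimethylnona-3,7-dien-1-yl]-3-methylcyclohex-3-ene-1-carboxylate | CC(C)(C)[Si](c1ccccc1)(c1ccccc1)OC/C=C(\C)CC/C=C(\C)CC[C@@H]1C(C)=CCC[C@@H]1C(=O)OC
F3 | step 4 | methyl (1S,2R)-2-[(3E,7E)-9-(tert-butyldiphenylsilyloxy)-3,7-dimethylnona-3,7-dien-1-yl]-1,3-dimethylcyclohex-3-ene-1-carboxylate | CC(C)(C)[Si](c1ccccc1)(c1ccccc1)OC/C=C(\C)CC/C=C(\C)CC[C@@H]1C(C)=CCC[C@]1(C)C(=O)OC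
F4 | step 2 | (6E,10E)-3-bromo-12-(tert-butyldiphenylsilyloxy)-2,6,10-trimethyldodeca-6,10-dien-2-ol (racemic) | CC(C)(C)[Si](c1ccccc1)(c1ccccc1)OC/C=C(\C)CC/C=C(\C)CCC(Br)C(C)(C)O
F5 | step 2 | tert-butyl{[(2E,6E)-9-(3,3-dimethyloxiran-2-yl)-3,7-dimethylnona-2,6-dien-1-yl]oxy}diphenylsilane (racemic) | CC(C)(C)[Si](c1ccccc1)(c1ccccc1)OC/C=C(\C)CC/C=C(\C)CCC1OC1(C)C
F6 | step 2 | (4E,8E)-10-(tert-butyldiphenylsilyloxy)-4,8-dimethyldeca-4,8-dienal | CC(C)(C)[Si](c1ccccc1)(c1ccccc1)OC/C=C(\C)CC/C=C(\C)CCC=O
F7 | step 5 | [(1S,2R)-2-[(3E,7E)-9-(tert-butyldiphenylsilyloxy)-3,7-dimethylnona-3,7-dien-1-yl]-1,3-dimethylcyclohex-3-en-1-yl]methanol | CC(C)(C)[Si](c1ccccc1)(c1ccccc1)OC/C=C(\C)CC/C=C(\C)CC[C@@H]1C(C)=CCC[C@]1(C)CO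
F8 | step 5 | [(1S,2R)-2-[(3E,7E)-9-(tert-butyldiphenylsilyloxy)-3,7-dimethylnona-3,7-dien-1-yl]-1,3-dimethylcyclohex-3-en-1-yl]methyl 4-methylbenzenesulfonate | CC(C)(C)[Si](c1ccccc1)(c1ccccc1)OC/C=C(\C)CC/C=C(\C)CC[C@@H]1C(C)=CCC[C@]1(C)COS(=O)(=O)c1ccc(C)cc1
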